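Numbering the target as a bicyclo[3.3.1]nonan-9-one (C1 bridgehead CH, C2 CHOH, C3 CHN, C4 CH2, C5 bridgehead C–OH, C6–C7 epoxide, C8 CHOH), everything rests on the C1–C2 aldol bond of the amide-bearing ring C1–C2–C3–C4–C5–C9. The key step exploits the β-hydroxy ketone C9(=O)–C1–C2(OH): C9 is flanked by the quaternary carbinol C5 and can enolise only toward C1. Its precursor is a constitutional isomer of the target, an epoxy-hydroxycyclohexanone spiro-fused to a lactol. Base opens the lactol and a reversible aldol closes the ring, sets C1 and C2, and funnels both anomers (and any C3 epimer) into the chair–chair product. The cyclohexane core derives from an enantioselectively epoxidised methoxyquinone monoketal.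

Key step: step 10

Remark: the sense of induction in step 2 is assigned by analogy with related cinchona phase-transfer epoxidations; the pseudo-enantiomeric cinchoninium salt would be used if the antipode forms.

Step 1
Reactants: 1 2,4-dimethoxyphenol
Product: 2 2,4,4-trimethoxycyclohexa-2,5-dien-1-one
Conditions: PhI(OAc)2, MeOH, 0 °C
Reagents that add atoms: methanol, CO
Why: Hypervalent-iodine oxidative dearomatisation of a 4-alkoxyphenol in methanol (quinone monoketal formation) should trap the phenoxenium equivalent at the para carbon that already bears OMe; no stereocenter is formed.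

Step 2
Reactants: 2 2,4,4-trimethoxycyclohexa-2,5-dien-1-one
Product: 3 (1S,6R)-3,5,5-trimethoxy-7-oxabicyclo[4.1.0]hept-3-en-2-one
Conditions: t-BuOOH, aq. NaOH, N-benzylcinchonidinium chloride (10 mol%), toluene, 0 °C; recrystallisation
Reagents that add atoms: tert-butyl hydroperoxide, CC(C)(C)OO
Why: Weitz–Scheffer nucleophilic epoxidation under cinchona phase-transfer catalysis should attack only the unsubstituted enone arm (the 2-methoxy arm is electron-rich), and the chiral ion pair selects one enantiotopic face, setting both epoxide carbons.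

Step 3
Reactants: 4 1,1-dimethoxypropan-2-one; 5 (R)-2-methylpropane-2-sulfinamide
Product: 6 (R,E)-N-(1,1-dimethoxypropan-2-ylidene)-2-methylpropane-2-sulfinamide
Conditions: Ti(OEt)4, THF, 65 °C
Reagents that add atoms: none
Why: Titanium(IV)-mediated condensation of a ketone with tert-butanesulfinamide (N-sulfinyl ketimine formation) should leave the acetal untouched and give the E-imine with sulfur anti to the branched acetal carbon.

Step 4
Reactants: 6 (R,E)-N-(1,1-dimethoxypropan-2-ylidene)-2-methylpropane-2-sulfinamide; 3 (1S,6R)-3,5,5-trimethoxy-7-oxabicyclo[4.1.0]hept-3-en-2-one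
Product: 8 (R)-N-{(E)-1-[(1S,2S,6R)-2-hydroxy-3,5,5-trimethoxy-7-oxabicyclo[4.1.0]hept-3-en-2-yl]-3,3-dimethoxypropan-2-ylidene}-2-methylpropane-2-sulfinamide (tertiary OH cis to the epoxide), via lithium aza-enolate of 6 (methyl-deprotonated) 7 (not isolated)
Conditions: LDA (1.0 equiv), THF, −78 °C; then 3, −78 °C; H2O quench at −78 °C
Reagents that add atoms: none
Why: Aza-enolate (metalloenamine) aldol-type 1,2-addition to the ketone should occur anti to the epoxide oxygen, as organometallic additions to epoxyquinone monoketals do, placing the new tertiary OH cis to the epoxide.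

Step 5
Reactants: 8 β-hydroxy N-sulfinyl ketimine
Product: 9 (R)-N-{(2S)-1-[(1S,2S,6R)-2-hydroxy-3,5,5-trimethoxy-7-oxabicyclo[4.1.0]hept-3-en-2-yl]-3,3-dimethoxypropan-2-yl}-2-methylpropane-2-sulfinamide
Conditions: L-Selectride (2.5 equiv), THF, −78 °C; then H2O
Reagents that add atoms: none
Why: Sulfinyl-controlled hydride reduction of an N-tert-butanesulfinyl ketimine with a bulky, non-chelating trialkylborohydride should give the (S)-amine carbon from the (R)-sulfinyl E-imine through the open transition state; ketal, acetal and epoxide are inert at −78 °C.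

Step 6
Reactants: 9 sulfinamide; 10 (2E)-dec-2-enoic acid
Product: 12 (2E)-N-{(2S)-1-[(1S,2S,6R)-2-hydroxy-3,5,5-trimethoxy-7-oxabicyclo[4.1.0]hept-3-en-2-yl]-3,3-dimethoxypropan-2-yl}dec-2-enamide, via (1S,2S,6R)-2-[(2S)-2-amino-3,3-dimethoxypropyl]-3,5,5-trimethoxy-7-oxabicyclo[4.1.0]hept-3-en-2-ol (formed as its hydrochloride) 11 (not isolated)
Conditions: HCl (4 M in dioxane, 2 equiv), MeOH, 0 °C, evaporation; then 10, EDC·HCl, HOBt, NaHCO3, DMF, 0 °C → rt
Reagents that add atoms: none
Why: Acidolysis of the N–S bond in methanol (ketal and acetal persist, and the ammonium ion protects the neighbouring acetal) followed by carbodiimide amide coupling; no stereocenter is touched, and the amine is acylated before any electrophilic vinylogous ester is unveiled.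

Step 7
Reactants: 12 amide with ring ketal and side-chain acetal
Product: 13 (2E)-N-[(1S,2S,4'S,6R)-5'-hydroxy-3-methoxy-5-oxospiro[7-oxabicyclo[4.1.0]hept-3-ene-2,2'-oxolan]-4'-yl]dec-2-enamide (lactol, anomeric mixture)
Conditions: TFA, H2O, CH2Cl2, 0 °C → rt
Reagents that add atoms: water, O
Why: Aqueous acid hydrolysis of the vinylogous ortho ester and of the acetal: water should attack the dimethoxyallyl cation at the less hindered terminus remote from the quaternary carbinol, leaving the methyl enol ether next to it, and the freed aldehyde is captured by the tertiary OH as a five-membered lactol.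

Step 8
Reactants: 13 spiro-lactol vinylogous ester
Product: 14 (2E)-N-[(1S,2S,4'S,5S,6S)-5,5'-dihydroxy-3-methoxyspiro[7-oxabicyclo[4.1.0]hept-3-ene-2,2'-oxolan]-4'-yl]dec-2-enamide (secondary OH cis to the epoxide)
Conditions: NaBH4, CeCl3·7H2O, MeOH–THF, −78 °C
Reagents that add atoms: none
Why: Luche 1,2-reduction of the vinylogous-ester ketone, with hydride arriving anti to the adjacent epoxide oxygen, should give the alcohol cis to the epoxide; the lactol is not reduced at −78 °C.

Step 9
Reactants: 14 enol ether allylic alcohol
Product: 16 (2E)-N-[(1S,2S,4'S,5S,6S)-5,5'-dihydroxy-3-oxospiro[7-oxabicyclo[4.1.0]heptane-2,2'-oxolan]-4'-yl]dec-2-enamide, via α-(acetoxymercurio) ketone 15 (not isolated)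
Conditions: Hg(OAc)2 (1.1 equiv), NaOAc, THF–H2O, 0 °C; then aq. KI
Reagents that add atoms: water, O; mercury(II) acetate, CC(=O)O[Hg]OC(C)=O (its atoms stay only in 15)
Why: Mercury(II)-assisted hydrolysis of a methyl enol ether (oxymercuration, loss of methanol, iodide demercuration) attacks the π bond under near-neutral conditions and so should avoid the protic ionisation of the allylic alcohol (Stork–Danheiser-type dehydration); no stereocenter changes.

Step 10
Reactants: 16 spiro-lactol β-hydroxy ketone
Product: 18 (2E)-N-[(1S,2R,3S,5S,6S,7S,8S)-6,7-epoxy-2,5,8-trihydroxy-9-oxobicyclo[3.3.1]nonan-3-yl]dec-2-enamide, via (2E)-N-{(2S)-1-[(1S,2S,5S,6S)-2,5-dihydroxy-3-oxo-7-oxabicyclo[4.1.0]heptan-2-yl]-3-oxopropan-2-yl}dec-2-enamide 17 (not isolated)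
Conditions: DBU (0.5 equiv), THF–MeOH, 0 °C → rt
Reagents that add atoms: none
Why: DBU opens the lactol to hydroxy keto aldehyde 17 (ring–chain tautomerism) and reversibly enolises the C9 ketone, whose only α-hydrogens are on C1 because C5 is the quaternary carbinol; the enolate then adds to the aldehyde carbon C2. The closest known reaction type is the base-mediated intramolecular aldol addition of a keto aldehyde held as its lactol. The six-membered carbocycle C1–C2–C3–C4–C5–C9 closes in the 6-(enolendo)-exo-trig mode; the side chain on C5 sits axial on the face anti to the epoxide, so only 1,3-diaxial bridging is possible and C1 is fixed by the ring constraint. C2 is controlled by the chair-like transition state and by equilibration, which place its OH axial, gauche to and hydrogen-bonded with the C9 carbonyl, while the C3 amide (set in step 5) lies equatorial; a C3 epimer would have to hold the amide endo against C7 and should drain through enolisation of 17. The step needs aldol closure to win over lactol re-formation and elimination: C–C bond formation in a chair–chair bicyclo[3.3.1]nonanone provides the driving force, and the product cannot dehydrate because C1 is a bridgehead. Both lactol anomers converge on the same product.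

Compound list
1 | 2,4-dimethoxyphenol | COc1ccc(O)c(OC)c1 | starting material
2 | 2,4,4-trimethoxycyclohexa-2,5-dien-1-one | COC1=CC(OC)(OC)C=CC1=O | intermediate
3 | (1S,6R)-3,5,5-trimethoxy-7-oxabicyclo[4.1.0]hept-3-en-2-one | COC1=CC(OC)(OC)[C@@H]2O[C@@H]2C1=O | intermediate
4 | 1,1-dimethoxypropan-2-one | CC(=O)C(OC)OC | starting material
5 | (R)-2-methylpropane-2-sulfinamide | CC(C)(C)[S@@](=O)N | starting material
6 | (R,E)-N-(1,1-dimethoxypropan-2-ylidene)-2-methylpropane-2-sulfinamide | C/C(=N\[S@](=O)C(C)(C)C)C(OC)OC | intermediate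
7 | lithium aza-enolate of 6 | C=C(N([Li])[S@](=O)C(C)(C)C)C(OC)OC | intermediate (not isolated)
8 | β-hydroxy N-sulfinyl ketimine (tertiary OH cis to epoxide) | COC1=CC(OC)(OC)[C@@H]2O[C@@H]2[C@@]1(O)C/C(=N\[S@](=O)C(C)(C)C)C(OC)OC | intermediate
9 | (R)-sulfinamide with (2S)-amine carbon | COC1=CC(OC)(OC)[C@@H]2O[C@@H]2[C@@]1(O)C[C@H](N[S@](=O)C(C)(C)C)C(OC)OC | intermediate
10 | (2E)-dec-2-enoic acid | CCCCCCC/C=C/C(=O)O | starting material
11 | (2S)-primary amine (formed as hydrochloride) | COC1=CC(OC)(OC)[C@@H]2O[C@@H]2[C@@]1(O)C[C@H](N)C(OC)OC | intermediate (not isolated)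
12 | (2E)-dec-2-enamide with ring ketal and side-chain acetal | COC1=CC(OC)(OC)[C@@H]2O[C@@H]2[C@@]1(O)C[C@H](NC(=O)/C=C/CCCCCCC)C(OC)OC | intermediate
13 | spiro-lactol vinylogous ester (anomeric mixture) | COC1=CC(=O)[C@@H]2O[C@@H]2[C@@]13C[C@H](NC(=O)/C=C/CCCCCCC)C(O)O3 | intermediate
14 | spiro-lactol enol ether, secondary OH cis to epoxide | COC1=C[C@H](O)[C@@H]2O[C@@H]2[C@@]13C[C@H](NC(=O)/C=C/CCCCCCC)C(O)O3 | intermediate
15 | α-(acetoxymercurio) ketone spiro-lactol | O=C1C([Hg]OC(C)=O)[C@H](O)[C@@H]2O[C@@H]2[C@@]13C[C@H](NC(=O)/C=C/CCCCCCC)C(O)O3 | intermediate (not isolated)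
16 | spiro-lactol β-hydroxy ketone (isomer of the target) | O=C1C[C@H](O)[C@@H]2O[C@@H]2[C@@]13C[C@H](NC(=O)/C=C/CCCCCCC)C(O)O3 | intermediate
17 | open hydroxy keto aldehyde | O=C[C@H](C[C@@]1(O)C(=O)C[C@H](O)[C@@H]2O[C@@H]21)NC(=O)/C=C/CCCCCCC | intermediate (not isolated)
18 | (2E)-N-[(1S,2R,3S,5S,6S,7S,8S)-6,7-epoxy-2,5,8-trihydroxy-9-oxobicyclo[3.3.1]nonan-3-yl]dec-2-enamide | CCCCCCC/C=C/C(=O)N[C@H]1C[C@@]2(O)C(=O)[C@H]([C@H](O)[C@@H]3O[C@@H]32)[C@H]1O | target

Total step count: 10. Longest linear sequence: 9 steps (1, 2, 4–10 from compound 1); step 3 is a one-step side branch.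

Steps most likely to fail

Step 10: the lactol may be too stable for the aldol equilibrium to drain it, or base may cause C3 epimerisation or attack of the lactol alkoxide on the epoxide faster than closure. The fallback is a base-free, irreversible samarium Reformatsky-type closure that sets out from 14 and comes back at 18. Bromo-hydration of the enol ether (NBS, NaHCO3, THF–H2O, 0 °C) should give the α-bromo ketone spiro-lactol F1. SmI2 (THF, −78 °C) then generates the samarium(III) enolate regiospecifically at C1, and chelated aldol addition to the ring-opened aldehyde should give 18.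

Step 9: the C8 hydroxyl may be lost by ionisation or β-elimination from the organomercurial, giving the enone. The fallback is a protecting-group detour from 14 back to 16. Silylation of both hydroxyls (TESOTf, 2,6-lutidine, CH2Cl2, −78 °C) gives the bis(triethylsilyl) ether F2. Enol ether hydrolysis with oxalic acid on wet silica, now without an ionisable allylic OH, gives the silylated ketone F3. HF·pyridine in THF then returns 16.

Step 4: the basic aza-enolate may enolise or degrade the epoxy ketone, the addition may revert, or facial selectivity may be poor. The fallback decouples C–C bond formation from nitrogen introduction, setting out from 4 and 3 and coming back at 8. Ketone 4 is deprotonated at the methyl group (LDA, THF, −78 °C) to the less basic lithium enolate F4. Aldol addition to 3, anti to the epoxide, gives the β-hydroxy ketone F5, which is condensed with 5 (Ti(OEt)4, THF) to give 8.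

Further compounds
F1 | step 10 | α-bromo ketone spiro-lactol | O=C1C(Br)[C@H](O)[C@@H]2O[C@@H]2[C@@]13C[C@H](NC(=O)/C=C/CCCCCCC)C(O)O3
F2 | step 9 | bis(triethylsilyl) ether of 14 | COC1=C[C@H](O[Si](CC)(CC)CC)[C@@H]2O[C@@H]2[C@@]13C[C@H](NC(=O)/C=C/CCCCCCC)C(O[Si](CC)(CC)CC)O3
F3 | step 9 | bis(triethylsilyl) ether of 16 | O=C1C[C@H](O[Si](CC)(CC)CC)[C@@H]2O[C@@H]2[C@@]13C[C@H](NC(=O)/C=C/CCCCCCC)C(O[Si](CC)(CC)CC)O3
F4 | step 4 | lithium enolate of 4 | [Li]OC(=C)C(OC)OC
F5 | step 4 | β-hydroxy ketone from 3 and 4 | COC1=CC(OC)(OC)[C@@H]2O[C@@H]2[C@@]1(O)CC(=O)C(OC)OC
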